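Each exchange uses one incoming ligand and frees one leaving ligand, so their sum stays at the charge of incoming ligand.

| setting | zeta | Thursday's | Saturday's |
|---|---|---|---|
| starting complex | 0.034 M | 0.050 M | 0.050 M |
| incoming ligand | 1.05 equiv | 2.60 equiv | 1.10 equiv |
| remark | run made earlier |  |  |
| time |  | 15 min | 15 min |

zeta run (percent of the starting complex charged)

| time / min | starting complex / % | complex with four exchanged / % | complex with one exchanged / % | complex with two exchanged / % | over-reaction product / % |
|---|---|---|---|---|---|
| 0.417 | 76.9 | 0 | 20.2 | 3.5 | 0 |
| 0.667 | 68.9 | 0 | 24.6 | 6.6 | 0 |
| 1.00 | 61.5 | 0.3 | 26.7 | 11.4 | 0 |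
| 1.33 | 57.5 | 0.1 | 27.8 | 15.3 | 0 |
| 2.50 | 52.3 | 0 | 23.6 | 24.2 | 0 |
| 3.00 | 52.2 | 0.5 | 20.9 | 25.8 | 0.1 |
| 5.00 | 50.9 | 0 | 15.9 | 31.4 | 0.5 |

(scatter of a reading: 0.3 percentage points)

- the numbers in the tables scatter with a standard deviation of 0.3 percentage points
- a reading or a percentage of complex with four exchanged counts all its forms, free or not
- no earlier run changes the charge of incoming ligand; that part of a forecast is a guess

1. which of these there is most of at the end, counted by the starting complex in it, Thursday's (complex with one exchanged / complex with two exchanged / over-reaction product / starting complex)
2. which of these there is most of at the end, counted by the starting complex in it, Saturday's (complex with one exchanged / complex with two exchanged / over-reaction product / starting complex)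
3. the largest of these amounts at the end, in percent of the starting complex charged, Thursday's
4. the largest of these amounts at the end, in percent of the starting complex charged, Saturday's

First, is the time long enough? I take the zeta run's first reading and treat the ligand as held at its charge, as if pseudo-first-order. For the first exchange on Saturday's, counted forward, this gives an estimated half-life of 0.714 min. So 15 min holds 21.0 of these half-lives, and the first exchange on Saturday's has time to come to a stall.

So where does it stop? At the zeta run's last reading, the complexes with one and two exchanged have freed 0.787 equivalents, leaving at most 0.263 equivalents of incoming ligand, since any complex exchanged further holds some too. Yet starting complex has moved just from 52.3 % to 50.9 % since 2.50 min. I therefore define the stall quotient, the reaction quotient of the first exchange: [complex with one exchanged][leaving ligand] over [starting complex][incoming ligand]. The zeta run reads 0.935. It has no unit, so the equivalents matter here and the concentration cancels.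

Saturday's 1.10 equiv lies close to the zeta run's 1.05 equiv. I expect starting complex near 50.9 % on Saturday's, which is more than the complexes with one and two exchanged together held at the zeta run's last reading. Thursday's 2.60 equiv is more than two per complex, so I expect complex with two exchanged to lead there.

The forecast reasons “so the exchanges look reversible against the released ligand”. It gives complex with two exchanged at 62 % for Thursday's and starting complex at 49.5 % for Saturday's.

Thursday's gives complex with two exchanged at 49.4 %, which is 13 percentage points below the forecast, beside 17.6 % of over-reaction product. Saturday's gives starting complex at 51.1 %.

    complex with two exchanged + incoming ligand ⇌ leaving ligand + complex with three exchanged (K = 1.62, k = 0.0114 M⁻¹ s⁻¹)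
    complex with four exchanged → over-reaction product (k = 0.00854 s⁻¹)
    starting complex + incoming ligand ⇌ leaving ligand + complex with one exchanged (K = 1.10, k = 0.356 M⁻¹ s⁻¹)
    complex with three exchanged + incoming ligand ⇌ leaving ligand + complex with four exchanged (K = 2.50, k = 1.09 M⁻¹ s⁻¹)
    complex with one exchanged + incoming ligand ⇌ leaving ligand + complex with two exchanged (K = 18.1, k = 0.417 M⁻¹ s⁻¹)
    crystals ⇌ complex with four exchanged, rate k6*(cs6 - [complex with four exchanged]) while solid is left; crystals form when [complex with four exchanged] > cs6 (solubility = 31.0 mM, k = 0.0797 s⁻¹)

At the end of Saturday's, the stall quotient is 1.12. The neighbouring flask is Saturday's with 0.280 equiv of incoming ligand. That neighbour ends with 82.7 % starting complex, 9.21 % complex with one exchanged, 0.0128 M leaving ligand and 8.8 % of its incoming ligand unbound, which makes its stall quotient 1.15.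

The readings are calculated from invented constants.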